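## Analysis of the target

CNP0164025.1 (23) is an eremophilane sesquiterpenoid diester. Eremophilane numbering is used throughout: ring A is C1–C5 and C10, ring B is C5–C10, C14 is the methyl on C5, C15 the methyl on C4, and C11–C13 the isopropenyl group on C7; β is the face of C14.

- The core is a trans-fused decalin with a ketone at C8.
- The six stereocentres are 3R, 4R, 5R, 7S, 9S, 10R. The senecioate on C3 (α), the C4 methyl (β), the isopropenyl group on C7 (α) and the tiglate on C9 (α) are equatorial. Only the angular C5 methyl (β) is axial, anti to H10 (α).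
- The C3–C4–C5 triad carries two cis methyl groups, one on a quaternary carbon, and cannot be corrected by equilibration. C7 and C9 flank the ketone and already hold their favoured equatorial configurations.
- Sensitive features are the β,γ-unsaturated ketone (the isopropenyl alkene can slip into conjugation under acid or base), the α-acyloxy ketone at C9, and two different enoate esters that tolerate neither strong nucleophiles nor dissolving metals. The esters must therefore come last and in a fixed order.
- The difficulty is to build quaternary C5 next to C4 with the right relative configuration, then to dress ring B (C7 branch, C8 carbonyl, C9 oxygen, trans fusion) without disturbing C3–C5.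
- The strategy rests on ring B. The C8 oxygen has the three-carbon branch on its neighbour C7, and quaternary C5 lies two bonds beyond C7. With an alkene at C9=C10 this is the pattern of the ortho adduct of a 1-alkoxydiene C8=C9–C10=C5, grown on ring A, with a vinyl ketone.

## Retrosynthetic reasoning

**Ester bonds.** The C3–O acyl bond is cut first (23 to 21 and 22), then the C9–O acyl bond (20 to 18 and 19). The esters are the most fragile groups, so they are attached last. The C9 ester goes on while C3 is still silylated, which makes the two hydroxyl groups distinguishable without any selectivity problem.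

**C9–O and C10–H.** Ketol 18 is traced to enone 13 by removing the C9 oxygen and restoring the C9=C10 alkene. Direct enolisation of a trans-decal-8-one would favour the C7 side. Reduction of the enone with an alkali metal in ammonia instead gives the C8–C9 enolate only, and it delivers H10 on the α face, which sets the trans fusion. The enolate is held as silyl enol ether 15 and oxidised on the α face, anti to C14.

**C8 oxidation level and the isopropenyl group.** Enone 13 comes from allylic ether 11 by oxidation at C8, and 11 from methyl ketone 10 by methylenation of the acetyl carbonyl. The acetyl group must be converted first, because a C8 ketone next to a C7 acetyl group would be an enolised 1,3-diketone.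

**Ring B (key disconnection).** In 10 the bonds C5–C6 and C7–C8 are cut, giving diene 8 and enone 9. This single cut removes ring B, the quaternary centre, the C7 branch and the C8 oxygen, and it leaves the C9=C10 alkene exactly where the later enone needs it. The forward reaction must be ortho-selective and must add to the face of ring A anti to the C4 methyl.

**C9–C10.** Diene 8 is cut at the sp2–sp2 bond C9–C10 into enol triflate 6 and alkenylboronate 7. A cross-coupling transfers the E geometry of 7 unchanged. An alkoxymethylene olefination of the corresponding aldehyde would give E/Z mixtures, and the Z isomer is a poor diene.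

**C4–C15.** Triflate 6 is traced to enone 4 by cutting the C4–C15 bond. Conjugate addition of a methyl cuprate anti to the silyloxy group sets C4 trans to C3, and the enolate is captured as the C10=C5 enol triflate without any regiochemical ambiguity. A 2,3-dimethyl enone was not used: metal–ammonia reduction of a γ-silyloxy enone risks expelling the γ-oxygen, and hydride delivery anti to the silyloxy group would give the wrong C4 epimer.

**Ring A oxidation pattern.** Enone 4 comes from silyl ether 3 by allylic oxidation at C10, 3 from alcohol 2, and 2 from achiral enone 1 by catalytic asymmetric reduction, which sets C3 and with it the absolute configuration of the whole route.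

## Alternatives that were turned down

**Alternative 1:** The whole skeleton is cut back to the acyclic diphosphate A2 (farnesyl diphosphate). Aristolochene synthase, a Mg2+-dependent class one terpene cyclase, ionises A2, closes the ten-membered ring (C6–C7) and then the decalin (C5–C10). After a hydride shift from C5 to C4 and a methyl shift from C10 to C5 it releases (+)-aristolochene A1.
- For: one step forms both rings and sets C4, C5 and C7 in the configuration of 23, with the C9=C10 alkene in the same place as in the chosen route. On skeleton step economy and on absolute stereocontrol it is stronger than anything chemical.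
- Against: A1 carries no oxygen. C8 and C9 could be reached through allylic oxidation and the enone chemistry used here, although C1 is allylic too. C3 is an unactivated methylene with no directing group nearby, so a 3α-hydroxylation would need a dedicated oxygenase or an undirected C–H oxidation in the presence of two alkenes.
- Comparison: the chosen route carries the C3 oxygen from its first step and needs no site-selective C–H hydroxylation of ring A. It pays with a longer build-up of the skeleton.

**Alternative 2:** The C5–C10 bond is cut, giving the ten-membered (E)-enone A4 with an exocyclic methylene on C5. Fe(acac)3 (trivalent iron) and PhSiH3 transfer a hydrogen atom to the methylene carbon; the tertiary C5 radical adds across the ring to C10 of the enone and gives the trans-fused decalinone A3.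
- For: the quaternary centre, the C14 methyl and the trans ring fusion arise together, so no separate reduction is needed for C10; on this point it is stronger than the chosen route.
- Against: A4 is a medium ring with two stereocentres, an (E)-enone and a 1,1-disubstituted alkene, whose assembly needs a macrocyclisation and many steps. A3 has neither the C7 branch nor the C9 oxygen; both flank the ketone and need enolate chemistry on each side in turn, and an isopropenyl group cannot be introduced by simple alkylation. The C5 configuration relative to C4 depends on the conformation of the ten-membered ring in the cyclisation.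
- Comparison: in the chosen route the C7 branch and the C8 oxygen arrive in the ring-forming step, and the enone fixes which side of the ketone is functionalised.

**Alternative 3:** Ring A is cut at C4–C5 and C1–C10, giving the quinone A6 (2-methoxy-5-methyl-1,4-benzoquinone) and the (Z)-silyloxydiene A7. Under TiCl2(O-i-Pr)2 with BINOL (a chelating chiral Lewis acid of tetravalent titanium) the diene adds endo to the methyl-bearing alkene of A6 and gives the cis-fused adduct A5.
- For: a catalytic enantioselective, convergent step from achiral partners sets C4, C5 and C10 together, with the C8 oxygen present as an enol ether and C3 as a silyl enol ether. On absolute stereocontrol in the ring-forming step it is stronger than the chosen route, which relies on an earlier asymmetric reduction and substrate control.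
- Against: A5 is cis-fused and needs C10 epimerisation. It has a surplus carbonyl at C6 to remove and a C9 ketone to reduce with stereocontrol. It lacks the C7 branch, and its C3 ketone must later be reduced to the 3α-alcohol. The (Z)-diene reacts slowly.
- Comparison: the chosen route reaches the ring B oxidation pattern with one oxidation and one reduction and no deoxygenation.

Key step: step 6

## Route

Assumption: the (S)-oxazaborolidine is taken to give the (R)-carbinol 2 (alkenyl flank acting as the large group); if the sense is the opposite, the (R)-catalyst is used.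

Step 1
Reactants: 1 3-methylcyclohex-2-en-1-one
Product: 2 (R)-3-methylcyclohex-2-en-1-ol
Conditions: (S)-2-methyl-CBS-oxazaborolidine (10 mol%), catecholborane, toluene, −78 °C
Reagents that add atoms: none
Why: Corey–Bakshi–Shibata reduction: the oxazaborolidine binds the carbonyl oxygen anti to the alkenyl flank and catecholborane delivers hydride to one face, which should set C3 as R. 1,2-Reduction is expected because catecholborane does not hydroborate the alkene at −78 °C.

Step 2
Reactants: 2 (R)-3-methylcyclohex-2-en-1-ol
Product: 3 (R)-triisopropyl[(3-methylcyclohex-2-en-1-yl)oxy]silane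
Conditions: TIPSCl, imidazole, DMAP (cat.), DMF, rt
Reagents that add atoms: triisopropylsilyl chloride, CC(C)[Si](Cl)(C(C)C)C(C)C
Why: Standard silylation of a secondary allylic alcohol. The bulky silyl ether is chosen to survive the cuprate, palladium, DDQ, dissolving-metal and peracid steps and to shield the carbinol C–H in step 3.

Step 3
Reactants: 3 (R)-triisopropyl[(3-methylcyclohex-2-en-1-yl)oxy]silane
Product: 4 (R)-2-methyl-4-(triisopropylsilyloxy)cyclohex-2-en-1-one
Conditions: CrO3, 3,5-dimethylpyrazole, CH2Cl2, −20 °C
Reagents that add atoms: chromium trioxide, O=[Cr](=O)=O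
Why: Allylic C–H oxidation of a trisubstituted cyclohexene with the CrO3–3,5-dimethylpyrazole complex should turn the ring methylene next to the methyl-bearing alkene carbon (C10) into the enone carbonyl. The methyl group is less reactive than the ring CH2 and the carbinol C–H is shielded by the silyl group; the stereocentre is not touched.

Step 4
Reactants: 4 (R)-2-methyl-4-(triisopropylsilyloxy)cyclohex-2-en-1-one
Product: 6 (3R,4R)-2,3-dimethyl-4-(triisopropylsilyloxy)cyclohex-1-en-1-yl trifluoromethanesulfonate, via lithium enolate 5 (not isolated)
Conditions: Me2CuLi (from CuI and MeLi), Et2O, −78 to −20 °C; then PhNTf2, THF, −78 °C to rt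
Reagents that add atoms: lithium dimethylcuprate, [Li+].C[Cu-]C; N-phenylbis(trifluoromethanesulfonimide), O=S(=O)(N(c1ccccc1)S(=O)(=O)C(F)(F)F)C(F)(F)F
Why: Conjugate addition of a lithium dialkylcuprate to a 4-silyloxycyclohexenone takes place anti to the γ-silyloxy group, which should set the C4 methyl trans to the C3 oxygen. The enolate is captured on oxygen by PhNTf2, which fixes the tetrasubstituted C10=C5 enol triflate regiospecifically.

Step 5
Reactants: 6 (3R,4R)-2,3-dimethyl-4-(triisopropylsilyloxy)cyclohex-1-en-1-yl trifluoromethanesulfonate; 7 (E)-2-(2-ethoxyethenyl)-4,4,5,5-tetramethyl-1,3,2-dioxaborolane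
Product: 8 triisopropyl{[(1R,2R)-4-[(E)-2-ethoxyethenyl]-2,3-dimethylcyclohex-3-en-1-yl]oxy}silane
Conditions: Pd(PPh3)4 (5 mol%), aq. K3PO4, 1,4-dioxane, 70 °C; chromatography on basic alumina
Reagents that add atoms: none
Why: Suzuki–Miyaura coupling of an enol triflate with an alkenylboronate under zerovalent palladium catalysis. Both partners couple with retention, so the E geometry of 7 is carried into the 1-ethoxydiene, and the basic medium protects the enol ether.

Step 6
Reactants: 8 triisopropyl{[(1R,2R)-4-[(E)-2-ethoxyethenyl]-2,3-dimethylcyclohex-3-en-1-yl]oxy}silane; 9 but-3-en-2-one (methyl vinyl ketone)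
Product: 10 7α-acetyl-8α-ethoxy-4β,5β-dimethyl-3α-(triisopropylsilyloxy)octal-9-ene (3R,4R,5R,7R,8S)
Conditions: 9 (5 equiv), BHT (trace), CH2Cl2, 13 kbar, 25–40 °C
Reagents that add atoms: none
Why: The reaction is a concerted, asynchronous [4+2] cycloaddition of normal electron demand between the 1-ethoxydiene C8=C9–C10=C5 and the enone, in which the C5–C6 bond to the enone β-carbon is more advanced than the C7–C8 bond. The closest known reaction type is the ortho-selective Diels–Alder reaction of 1-alkoxy-1,3-dienes, semicyclic 1-vinylcyclohexenes included, with vinyl ketones under thermal or high-pressure conditions. Ring B closes in this intermolecular step as a six-membered ring through two new σ-bonds formed suprafacially on both partners, and the C9=C10 alkene is left behind. The ethoxy donor on C8 puts the largest HOMO coefficient on C5, which pairs with the enone β-carbon, so the acetyl group should land on C7 next to C8. C5 is set by the face of attack: the C4 methyl is held pseudoaxial by A(1,2) strain with C14, and the dienophile should add anti to it, on the α face, so that C14 ends cis to C15. The E geometry of the enol ether places the ethoxy group α at C8, and the endo orientation of the acetyl group, favoured by the compact transition state under pressure, places it cis to the ethoxy group (7α). The step must deliver the regiochemistry and the C5 configuration; C8 is later oxidised and C7 sits α to the future ketone, where the 7α arrangement is also the stable one. The C14 methyl on the inside of the diene terminus raises the barrier, which is why pressure is used in place of a strong Lewis acid that would hydrolyse or polymerise the enol ether.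

Step 7
Reactants: 10 7α-acetyl-8α-ethoxy-4β,5β-dimethyl-3α-(triisopropylsilyloxy)octal-9-ene
Product: 11 8α-ethoxy-7α-isopropenyl-4β,5β-dimethyl-3α-(triisopropylsilyloxy)octal-9-ene (3R,4R,5R,7S,8S)
Conditions: Ph3PCH3Br, KN(SiMe3)2, THF, 0 °C to rt
Reagents that add atoms: methyltriphenylphosphonium bromide, C[P+](c1ccccc1)(c1ccccc1)c1ccccc1.[Br-]
Why: Wittig methylenation of a methyl ketone. The non-stabilised ylide should add to the carbonyl faster than it deprotonates the branched α-carbon C7, so the C7 configuration and the β-ethoxy group are expected to be kept.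

Step 8
Reactants: 11 8α-ethoxy-7α-isopropenyl-4β,5β-dimethyl-3α-(triisopropylsilyloxy)octal-9-ene
Product: 13 7α-isopropenyl-4β,5β-dimethyl-3α-(triisopropylsilyloxy)octal-9-en-8-one (3R,4R,5R,7S), via hemiketal 12 (not isolated)
Conditions: DDQ (1.5 equiv), CH2Cl2/pH 7 phosphate buffer (10:1), 0 °C to rt
Reagents that add atoms: water, O
Why: DDQ oxidation of an allylic ether, the reaction type that cleaves prenyl ethers: hydride is abstracted from C8, which is activated by the ether oxygen and by the C9=C10 alkene with its fully substituted terminus. Water adds to the oxocarbenium ion and the hemiketal loses ethanol to give the enone. The silyl ether, the isopropenyl group and C7 should be inert in the buffered medium.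

Step 9
Reactants: 13 7α-isopropenyl-4β,5β-dimethyl-3α-(triisopropylsilyloxy)octal-9-en-8-one
Product: 15 trans-fused 7α-isopropenyl-4β,5β-dimethyl-3α-(triisopropylsilyloxy)-8-(trimethylsilyloxy)-10α-H-octal-8-ene, via lithium enolate 14 (not isolated)
Conditions: Li, NH3(l)/THF, t-BuOH (1.0 equiv), −78 °C; isoprene; NH3 evaporated; then TMSCl, Et3N, THF, −78 to 0 °C
Reagents that add atoms: chlorotrimethylsilane, C[Si](C)(C)Cl; lithium, [Li] (held only in 14)
Why: Dissolving-metal (Birch-type) reduction of an octalenone: the C10 carbanion is protonated axially on the α face, anti to the angular methyl, which should give the trans ring fusion. The C8–C9 lithium enolate forms regiospecifically and is trapped on oxygen; the isolated isopropenyl alkene and the silyl ether are inert to Li/NH3.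

Step 10
Reactants: 15 trans-fused 7α-isopropenyl-4β,5β-dimethyl-3α-(triisopropylsilyloxy)-8-(trimethylsilyloxy)-10α-H-octal-8-ene
Product: 18 9α-hydroxy-7α-isopropenyl-4β,5β-dimethyl-3α-(triisopropylsilyloxy)-trans-decal-8-one (3R,4R,5R,7S,9S,10R), via silyloxy epoxide 16 (not isolated), via 9α-trimethylsilyloxy ketone 17 (not isolated)
Conditions: mCPBA (1.05 equiv), NaHCO3, CH2Cl2, −20 °C; then 1 M HCl, THF, 0 °C
Reagents that add atoms: 3-chloroperbenzoic acid, O=C(OO)c1cccc(Cl)c1
Why: Rubottom oxidation: the peracid should epoxidise the electron-rich silyl enol ether much faster than the 1,1-disubstituted alkene, and from the α face, because the β face at C9 is blocked by the 1,3-diaxial C14 methyl. Epoxide opening with 1,4-silyl shift and acidic removal of the trimethylsilyl group should give the equatorial 9α-alcohol.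

Step 11
Reactants: 18 9α-hydroxy-7α-isopropenyl-4β,5β-dimethyl-3α-(triisopropylsilyloxy)-trans-decal-8-one; 19 (E)-2-methylbut-2-enoyl chloride (tigloyl chloride)
Product: 20 7α-isopropenyl-4β,5β-dimethyl-9α-tigloyloxy-3α-(triisopropylsilyloxy)-trans-decal-8-one
Conditions: 19, pyridine, DMAP (cat.), CH2Cl2, 0 °C to rt
Reagents that add atoms: none
Why: Pyridine/DMAP acylation of the secondary α-ketol with an acid chloride. C3 is still silylated, so only C9 is esterified, and the E geometry of the tigloyl group is the stable one.

Step 12
Reactants: 20 7α-isopropenyl-4β,5β-dimethyl-9α-tigloyloxy-3α-(triisopropylsilyloxy)-trans-decal-8-one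
Product: 21 3α-hydroxy-7α-isopropenyl-4β,5β-dimethyl-9α-tigloyloxy-trans-decal-8-one
Conditions: HF·pyridine, pyridine, THF, 0 °C to rt
Reagents that add atoms: none
Why: Fluoride-mediated cleavage of the silyl ether under buffered, weakly acidic conditions. These should leave the α-acyloxy ketone, the tiglate and the β,γ-unsaturated ketone unchanged, whereas basic fluoride could cause acyl migration or enolisation.

Step 13
Reactants: 21 3α-hydroxy-7α-isopropenyl-4β,5β-dimethyl-9α-tigloyloxy-trans-decal-8-one; 22 3-methylbut-2-enoyl chloride (senecioyl chloride)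
Product: 23 CNP0164025.1 (3R,4R,5R,7S,9S,10R)
Conditions: 22, pyridine, DMAP (cat.), CH2Cl2, 0 °C
Reagents that add atoms: none
Why: Acylation of the equatorial C3 alcohol with the acid chloride. A weak base at 0 °C is used to avoid vinylketene formation and deconjugation of the senecioyl group, and C3 keeps its configuration because its C–O bond is not broken.

## Compound list

1 | 3-methylcyclohex-2-en-1-one | CC1=CC(=O)CCC1 | starting material
2 | (R)-3-methylcyclohex-2-en-1-ol | CC1=C[C@H](O)CCC1 | intermediate
3 | (R)-triisopropyl[(3-methylcyclohex-2-en-1-yl)oxy]silane | CC1=C[C@H](O[Si](C(C)C)(C(C)C)C(C)C)CCC1 | intermediate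
4 | (R)-2-methyl-4-(triisopropylsilyloxy)cyclohex-2-en-1-one | CC1=C[C@H](O[Si](C(C)C)(C(C)C)C(C)C)CCC1=O | intermediate
5 | lithium (3R,4R)-2,3-dimethyl-4-(triisopropylsilyloxy)cyclohex-1-en-1-olate | [Li]OC1=C(C)[C@@H](C)[C@H](O[Si](C(C)C)(C(C)C)C(C)C)CC1 | intermediate (not isolated)
6 | (3R,4R)-2,3-dimethyl-4-(triisopropylsilyloxy)cyclohex-1-en-1-yl trifluoromethanesulfonate | O=S(=O)(OC1=C(C)[C@@H](C)[C@H](O[Si](C(C)C)(C(C)C)C(C)C)CC1)C(F)(F)F | intermediate
7 | (E)-2-(2-ethoxyethenyl)-4,4,5,5-tetramethyl-1,3,2-dioxaborolane | CCO/C=C/B1OC(C)(C)C(C)(C)O1 | starting material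
8 | triisopropyl{[(1R,2R)-4-[(E)-2-ethoxyethenyl]-2,3-dimethylcyclohex-3-en-1-yl]oxy}silane | CCO/C=C/C1=C(C)[C@@H](C)[C@H](O[Si](C(C)C)(C(C)C)C(C)C)CC1 | intermediate
9 | but-3-en-2-one (methyl vinyl ketone) | C=CC(C)=O | starting material
10 | 7α-acetyl-8α-ethoxy-4β,5β-dimethyl-3α-(triisopropylsilyloxy)octal-9-ene (3R,4R,5R,7R,8S) | CC(=O)[C@@H]1C[C@]2(C)[C@@H](C)[C@H](O[Si](C(C)C)(C(C)C)C(C)C)CCC2=C[C@@H]1OCC | intermediate
11 | 8α-ethoxy-7α-isopropenyl-4β,5β-dimethyl-3α-(triisopropylsilyloxy)octal-9-ene (3R,4R,5R,7S,8S) | C=C(C)[C@@H]1C[C@]2(C)[C@@H](C)[C@H](O[Si](C(C)C)(C(C)C)C(C)C)CCC2=C[C@@H]1OCC | intermediate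
12 | 8-ethoxy-8-hydroxy-7α-isopropenyl-4β,5β-dimethyl-3α-(triisopropylsilyloxy)octal-9-ene (hemiketal, C8 undefined) | C=C(C)[C@@H]1C[C@]2(C)[C@@H](C)[C@H](O[Si](C(C)C)(C(C)C)C(C)C)CCC2=CC1(O)OCC | intermediate (not isolated)
13 | 7α-isopropenyl-4β,5β-dimethyl-3α-(triisopropylsilyloxy)octal-9-en-8-one (3R,4R,5R,7S) | C=C(C)[C@@H]1C[C@]2(C)[C@@H](C)[C@H](O[Si](C(C)C)(C(C)C)C(C)C)CCC2=CC1=O | intermediate
14 | lithium C8–C9 enolate of the trans-fused 7α-isopropenyl-4β,5β-dimethyl-3α-(triisopropylsilyloxy)decal-8-one (10α-H) | C=C(C)[C@@H]1C[C@]2(C)[C@@H](C)[C@H](O[Si](C(C)C)(C(C)C)C(C)C)CC[C@H]2C=C1O[Li] | intermediate (not isolated)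
15 | trans-fused 7α-isopropenyl-4β,5β-dimethyl-3α-(triisopropylsilyloxy)-8-(trimethylsilyloxy)-10α-H-octal-8-ene | C=C(C)[C@@H]1C[C@]2(C)[C@@H](C)[C@H](O[Si](C(C)C)(C(C)C)C(C)C)CC[C@H]2C=C1O[Si](C)(C)C | intermediate
16 | 8α,9α-epoxy-7α-isopropenyl-4β,5β-dimethyl-3α-(triisopropylsilyloxy)-8β-(trimethylsilyloxy)-trans-decalin | C=C(C)[C@@H]1C[C@]2(C)[C@@H](C)[C@H](O[Si](C(C)C)(C(C)C)C(C)C)CC[C@H]2[C@@H]3O[C@]13O[Si](C)(C)C | intermediate (not isolated)
17 | 7α-isopropenyl-4β,5β-dimethyl-3α-(triisopropylsilyloxy)-9α-(trimethylsilyloxy)-trans-decal-8-one | C=C(C)[C@@H]1C[C@]2(C)[C@@H](C)[C@H](O[Si](C(C)C)(C(C)C)C(C)C)CC[C@H]2[C@H](O[Si](C)(C)C)C1=O | intermediate (not isolated)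
18 | 9α-hydroxy-7α-isopropenyl-4β,5β-dimethyl-3α-(triisopropylsilyloxy)-trans-decal-8-one (3R,4R,5R,7S,9S,10R) | C=C(C)[C@@H]1C[C@]2(C)[C@@H](C)[C@H](O[Si](C(C)C)(C(C)C)C(C)C)CC[C@H]2[C@H](O)C1=O | intermediate
19 | (E)-2-methylbut-2-enoyl chloride (tigloyl chloride) | C/C=C(\C)C(=O)Cl | starting material
20 | 7α-isopropenyl-4β,5β-dimethyl-9α-tigloyloxy-3α-(triisopropylsilyloxy)-trans-decal-8-one | C=C(C)[C@@H]1C[C@]2(C)[C@@H](C)[C@H](O[Si](C(C)C)(C(C)C)C(C)C)CC[C@H]2[C@H](OC(=O)/C(C)=C/C)C1=O | intermediate
21 | 3α-hydroxy-7α-isopropenyl-4β,5β-dimethyl-9α-tigloyloxy-trans-decal-8-one | C=C(C)[C@@H]1C[C@]2(C)[C@@H](C)[C@H](O)CC[C@H]2[C@H](OC(=O)/C(C)=C/C)C1=O | intermediate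
22 | 3-methylbut-2-enoyl chloride (senecioyl chloride) | CC(C)=CC(=O)Cl | starting material
23 | CNP0164025.1, 3α-senecioyloxy-9α-tigloyloxy-eremophil-11-en-8-one (3R,4R,5R,7S,9S,10R) | C=C(C)[C@@H]1C[C@]2(C)[C@@H](C)[C@H](OC(=O)C=C(C)C)CC[C@H]2[C@H](OC(=O)/C(C)=C/C)C1=O | target

## Step count and least certain steps

Total: 13 steps. Longest linear sequence: 13 steps, from 1 to 23.

**Step 6 (key step).** The cycloaddition may be slow because the C14 methyl sits on the inside of the diene terminus, so polymerisation of 9 and decomposition of the enol ether can compete. Facial discrimination may also be incomplete, because in the half-chair with a pseudoaxial C4 methyl the C3 silyloxy group is axial on the α face that the dienophile must use. Fallback, setting out from 8: acrolein, which is smaller and can be activated as its iminium ion by a chiral imidazolidinone salt (adding catalyst control over the face), should give the 7α-formyl-8α-ethoxy adduct F1. Addition of MeMgBr should give the 7-(1-hydroxyethyl) carbinol F2, and oxidation with Dess–Martin periodinane returns to 10.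

**Step 8.** Hydride abstraction at C8 may be too slow if the C8–H bond is poorly aligned with the C9=C10 π-system, which would let oxidation at other allylic positions compete. Fallback, setting out from 11: acid-promoted solvolysis (dilute HClO4, aqueous THF) should ionise the allylic ether to the C8–C9–C10 allyl cation, which water captures to give the secondary C8 allylic alcohol F3 and its transposed tertiary C10 isomer F4. Pyridinium chlorochromate, [C5H5NH][CrO3Cl], oxidises F3 directly and F4 by Babler–Dauben oxidative transposition, and both return to 13.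

**Step 3.** Site selectivity may be poor: oxidation could occur at the silyloxy-bearing carbon, with loss of the silyl group, or at the methyl group, or go too far. Fallback, setting out from 1: γ-oxidation of the enone (Pd(OH)2 on carbon, t-BuOOH, K2CO3) should give 2-methylcyclohex-2-ene-1,4-dione F5. Oxazaborolidine-catalysed reduction of its less hindered carbonyl, the one flanked by the unsubstituted alkene carbon, should give (R)-4-hydroxy-2-methylcyclohex-2-en-1-one F6, and silylation (TIPSCl, imidazole) returns to 4.

**Step 7.** The basic ylide may enolise the methyl ketone towards C7, leading to epimerisation at C7 or to β-elimination of ethoxide. Fallback, setting out from 10: Peterson olefination. Me3SiCH2Li with CeCl3, a weakly basic organocerium reagent, should add to the ketone to give the β-hydroxysilane F7, and KH in THF effects syn-elimination to 11.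

**Step 10.** The peracid may also epoxidise the isopropenyl group, or face selectivity at the enol ether may be lost. Fallback, setting out from 15: MeLi regenerates lithium enolate 14, which is hydroxylated with 2-(phenylsulfonyl)-3-phenyloxaziridine, an oxidant that does not epoxidise isolated alkenes, to give 18 directly. No new compound is made (F0).

## Further compounds

F1 | step 6 | 8α-ethoxy-7α-formyl-4β,5β-dimethyl-3α-(triisopropylsilyloxy)octal-9-ene | O=C[C@@H]1C[C@]2(C)[C@@H](C)[C@H](O[Si](C(C)C)(C(C)C)C(C)C)CCC2=C[C@@H]1OCC
F2 | step 6 | 8α-ethoxy-7α-(1-hydroxyethyl)-4β,5β-dimethyl-3α-(triisopropylsilyloxy)octal-9-ene (carbinol carbon undefined) | CC(O)[C@@H]1C[C@]2(C)[C@@H](C)[C@H](O[Si](C(C)C)(C(C)C)C(C)C)CCC2=C[C@@H]1OCC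
F3 | step 8 | 7α-isopropenyl-4β,5β-dimethyl-3α-(triisopropylsilyloxy)octal-9-en-8-ol (C8 undefined) | C=C(C)[C@@H]1C[C@]2(C)[C@@H](C)[C@H](O[Si](C(C)C)(C(C)C)C(C)C)CCC2=CC1O
F4 | step 8 | 7α-isopropenyl-4β,5β-dimethyl-3α-(triisopropylsilyloxy)octal-8-en-10-ol (C10 undefined) | C=C(C)[C@@H]1C[C@]2(C)[C@@H](C)[C@H](O[Si](C(C)C)(C(C)C)C(C)C)CCC2(O)C=C1
F5 | step 3 | 2-methylcyclohex-2-ene-1,4-dione | CC1=CC(=O)CCC1=O
F6 | step 3 | (R)-4-hydroxy-2-methylcyclohex-2-en-1-one | CC1=C[C@H](O)CCC1=O
F7 | step 7 | 8α-ethoxy-7α-[2-hydroxy-1-(trimethylsilyl)propan-2-yl]-4β,5β-dimethyl-3α-(triisopropylsilyloxy)octal-9-ene (carbinol carbon undefined) | C[Si](C)(C)CC(C)(O)[C@@H]1C[C@]2(C)[C@@H](C)[C@H](O[Si](C(C)C)(C(C)C)C(C)C)CCC2=C[C@@H]1OCC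
F0 | step 10 | none | none
A1 | alternative 1 | (+)-aristolochene | C=C(C)[C@@H]1C[C@]2(C)[C@@H](C)CCCC2=CC1
A2 | alternative 1 | (2E,6E)-farnesyl diphosphate | CC(C)=CCC/C(C)=C/CC/C(C)=C/COP(=O)(O)OP(=O)(O)O
A3 | alternative 2 | trans-fused 3-(tert-butyldimethylsilyloxy)-4,5-dimethyldecalin-8-one | C1C[C@]2(C)[C@@H](C)[C@H](O[Si](C)(C)C(C)(C)C)CC[C@H]2CC1=O
A4 | alternative 2 | (E)-cyclodec-9-en-8-one with 5-methylene, 4-methyl and 3-(tert-butyldimethylsilyloxy) groups (eremophilane numbering) | C=C1CCC(=O)/C=C/CC[C@@H](O[Si](C)(C)C(C)(C)C)[C@@H]1C
A5 | alternative 3 | cis-fused 8-methoxy-3-(tert-butyldimethylsilyloxy)-4,5-dimethyl bicyclic 2,7-diene-6,9-dione | O=C1C=C(OC)C(=O)[C@H]2CC=C(O[Si](C)(C)C(C)(C)C)[C@@H](C)[C@@]12C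
A6 | alternative 3 | 2-methoxy-5-methyl-1,4-benzoquinone | COC1=CC(=O)C(C)=CC1=O
A7 | alternative 3 | (Z)-3-(tert-butyldimethylsilyloxy)penta-1,3-diene | C=C/C(O[Si](C)(C)C(C)(C)C)=C/C
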